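**Retrosynthetic overview**
1. The 1,2-dioxane ring is formed last, by intramolecular oxa-Michael addition of a C6 tertiary hydroperoxide to a butenolide (sets C3, cis fusion); the hydroperoxide comes from cobalt-catalysed hydroperoxysilylation of a C6 1,1-disubstituted alkene.
2. The lactone ring is formed first, as a butenolide, by Z-selective olefination of a C3 aldehyde and lactonisation of the C4 tertiary alcohol; the C6 methylene comes from methylenation of a C6 ketone.
3. Key C4–C5 bond: enantioselective intermolecular Mukaiyama aldol addition of the enolsilane of methyl ketone 13 to methyl pyruvate, setting C4.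
4. Ketone 13 comes from (S)-citronellol (C8 from the chiral pool) by ozonolysis, acetylide alkylation and carboalumination/benzylation (E alkene).

Assumption: positions are named by plakortolide numbering (C1 lactone carbonyl, C3 and C6 the peroxide-bearing carbons, C4 the lactone-oxygen carbon, C8 the side-chain methine, C12=C13 the side-chain alkene), and both antipodes of the t-Bu-box ligand are taken as purchasable.

**Route**

Step 1
Reactants: 1 (S)-citronellol [(3S)-3,7-dimethyloct-6-en-1-ol]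
Product: 2 tert-butyl{[(3S)-3,7-dimethyloct-6-en-1-yl]oxy}dimethylsilane
Conditions: TBSCl, imidazole, DMF, rt
Reagents that add atoms: tert-butyldimethylsilyl chloride, CC(C)(C)[Si](C)(C)Cl
Why: Silyl ether protection of the primary alcohol masks it through the ozonolysis, alkylation and organoaluminium steps without touching the stereocentre.

Step 2
Reactants: 2 tert-butyl{[(3S)-3,7-dimethyloct-6-en-1-yl]oxy}dimethylsilane
Product: 4 (4S)-6-[(tert-butyldimethylsilyl)oxy]-4-methylhexan-1-ol, via ozonide 3 (not isolated)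
Conditions: O3, CH2Cl2, −78 °C; then NaBH4, MeOH, −78 °C → rt
Reagents that add atoms: ozone, [O-][O+]=O
Why: Ozonolysis with reductive work-up cleaves the only C=C present directly to the primary alcohol, the C8 stereocentre being remote and untouched.

Step 3
Reactants: 4 (4S)-6-[(tert-butyldimethylsilyl)oxy]-4-methylhexan-1-ol
Product: 5 tert-butyl{[(3S)-6-iodo-3-methylhexyl]oxy}dimethylsilane
Conditions: I2, PPh3, imidazole, CH2Cl2, 0 °C → rt
Reagents that add atoms: iodine, [I][I]
Why: Appel-type iodination converts the primary alcohol into the iodide by SN2 displacement of an oxyphosphonium group under buffered conditions that a TBS ether tolerates.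

Step 4
Reactants: 5 tert-butyl{[(3S)-6-iodo-3-methylhexyl]oxy}dimethylsilane
Product: 6 tert-butyldimethyl{[(3S)-3-methyloct-7-yn-1-yl]oxy}silane
Conditions: LiC≡CH·H2NCH2CH2NH2, DMSO, 10 °C → rt
Reagents that add atoms: lithium acetylide (ethylenediamine complex), [Li]C#C
Why: SN2 alkylation of lithium acetylide with an unhindered primary iodide in a dipolar aprotic solvent gives the terminal alkyne that carries C12 and C13.

Step 5
Reactants: 6 tert-butyldimethyl{[(3S)-3-methyloct-7-yn-1-yl]oxy}silane; 7 benzyl chloride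
Product: 9 tert-butyl{[(3S,7E)-3,7-dimethyl-9-phenylnon-7-en-1-yl]oxy}dimethylsilane, via alkenylalane 8 (not isolated)
Conditions: Me3Al, Cp2ZrCl2 (25 mol %), CH2Cl2, 0 °C → rt; then 7, Pd(PPh3)4 (5 mol %), THF, rt
Reagents that add atoms: trimethylaluminium, C[Al](C)C
Why: Negishi zirconium-catalysed carboalumination adds methyl and aluminium syn across the alkyne with methyl on the internal carbon, and the palladium-catalysed cross-coupling with benzyl chloride proceeds with retention, fixing the (E)-trisubstituted alkene.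

Step 6
Reactants: 9 tert-butyl{[(3S,7E)-3,7-dimethyl-9-phenylnon-7-en-1-yl]oxy}dimethylsilane
Product: 10 (3S,7E)-3,7-dimethyl-9-phenylnon-7-en-1-ol
Conditions: TBAF, THF, rt
Reagents that add atoms: none
Why: Fluoride-mediated desilylation frees the primary alcohol without affecting the skipped alkene.

Step 7
Reactants: 10 (3S,7E)-3,7-dimethyl-9-phenylnon-7-en-1-ol
Product: 11 (3S,7E)-3,7-dimethyl-9-phenylnon-7-enal
Conditions: Dess–Martin periodinane, CH2Cl2, 0 °C → rt
Reagents that add atoms: none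
Why: Dess–Martin oxidation stops cleanly at the aldehyde under near-neutral conditions that do not move the allylbenzene-type double bond.

Step 8
Reactants: 11 (3S,7E)-3,7-dimethyl-9-phenylnon-7-enal
Product: 12 (4S,8E)-4,8-dimethyl-10-phenyldec-8-en-2-ol (mixture of C2 epimers)
Conditions: MeMgBr, THF, −78 → 0 °C
Reagents that add atoms: methylmagnesium bromide, C[Mg]Br
Why: Grignard 1,2-addition installs the future C5 carbon, and the new carbinol centre is irrelevant because it is oxidised in the next step.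

Step 9
Reactants: 12 (4S,8E)-4,8-dimethyl-10-phenyldec-8-en-2-ol
Product: 13 (4S,8E)-4,8-dimethyl-10-phenyldec-8-en-2-one
Conditions: Dess–Martin periodinane, CH2Cl2, rt
Reagents that add atoms: none
Why: Dess–Martin oxidation of the secondary alcohol gives the methyl ketone that serves as the nucleophilic fragment of the key step.

Step 10
Reactants: 13 (4S,8E)-4,8-dimethyl-10-phenyldec-8-en-2-one
Product: 14 trimethyl{[(4S,8E)-4,8-dimethyl-10-phenyldeca-1,8-dien-2-yl]oxy}silane
Conditions: LiN(i-Pr)2, Me3SiCl (in situ quench), THF, −78 °C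
Reagents that add atoms: chlorotrimethylsilane, C[Si](C)(C)Cl
Why: Kinetic deprotonation by the bulky amide at the unhindered methyl group with immediate O-silylation (silyl enol ether formation) gives the terminal enolsilane regioselectively.

Step 11
Reactants: 14 trimethyl{[(4S,8E)-4,8-dimethyl-10-phenyldeca-1,8-dien-2-yl]oxy}silane; 15 methyl pyruvate
Product: 17 methyl (2R,6S,10E)-2-hydroxy-2,6,10-trimethyl-4-oxo-12-phenyldodec-10-enoate, via silyl ether 16 (not isolated)
Conditions: Cu(OTf)2 (10 mol %), (R,R)-t-Bu-box (11 mol %), THF, −78 °C; then 1 M HCl, THF, rt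
Reagents that add atoms: none
Why: In this catalytic enantioselective Mukaiyama aldol addition the pyruvate chelates the divalent copper centre of the C2-symmetric bis(oxazoline) complex, and the (R,R) ligand (antipode of the one that gives (S) adducts by si-face attack) exposes the re face of the ketone, so the enolsilane forms the C4–C5 bond and the (R)-tertiary carbinol while the remote C8 centre is a spectator.

Step 12
Reactants: 17 methyl (2R,6S,10E)-2-hydroxy-2,6,10-trimethyl-4-oxo-12-phenyldodec-10-enoate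
Product: 18 methyl (2R,6S,10E)-2,6,10-trimethyl-4-oxo-12-phenyl-2-[(triethylsilyl)oxy]dodec-10-enoate
Conditions: Et3SiOTf, 2,6-lutidine, CH2Cl2, −78 → 0 °C
Reagents that add atoms: triethylsilyl trifluoromethanesulfonate, CC[Si](CC)(CC)OS(=O)(=O)C(F)(F)F
Why: Silyl triflate silylation protects the hindered tertiary alcohol, which blocks retro-aldol cleavage and allows clean reduction of the ester later.

Step 13
Reactants: 18 methyl (2R,6S,10E)-2,6,10-trimethyl-4-oxo-12-phenyl-2-[(triethylsilyl)oxy]dodec-10-enoate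
Product: 19 methyl (2R,6S,10E)-2,6,10-trimethyl-4-methylidene-12-phenyl-2-[(triethylsilyl)oxy]dodec-10-enoate
Conditions: Zn, CH2Br2, TiCl4, THF/CH2Cl2, 0 °C → rt
Reagents that add atoms: dibromomethane, BrCBr
Why: Takai–Lombardo methylenation is non-basic and selective for ketones over esters, so the enolisable β-silyloxy ketone becomes the 1,1-disubstituted alkene without β-elimination.

Step 14
Reactants: 19 methyl (2R,6S,10E)-2,6,10-trimethyl-4-methylidene-12-phenyl-2-[(triethylsilyl)oxy]dodec-10-enoate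
Product: 20 (2R,6S,10E)-2,6,10-trimethyl-4-methylidene-12-phenyl-2-[(triethylsilyl)oxy]dodec-10-enal
Conditions: i-Bu2AlH (1.2 equiv), CH2Cl2, −78 °C; MeOH, then aq. potassium sodium tartrate
Reagents that add atoms: none
Why: Partial hydride reduction of the α-silyloxy ester stops at the aldehyde because the chelated aluminium hemiacetal survives at −78 °C until work-up, and the quaternary C4 centre cannot epimerise.

Step 15
Reactants: 20 (2R,6S,10E)-2,6,10-trimethyl-4-methylidene-12-phenyl-2-[(triethylsilyl)oxy]dodec-10-enal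
Product: 21 methyl (2Z,4R,8S,12E)-4,8,12-trimethyl-6-methylidene-14-phenyl-4-[(triethylsilyl)oxy]tetradeca-2,12-dienoate
Conditions: (CF3CH2O)2P(O)CH2CO2Me, KN(SiMe3)2, 18-crown-6, THF, −78 °C
Reagents that add atoms: methyl bis(2,2,2-trifluoroethyl)phosphonoacetate, COC(=O)CP(=O)(OCC(F)(F)F)OCC(F)(F)F
Why: The Still–Gennari variant of the Horner–Wadsworth–Emmons olefination is kinetically (Z)-selective, placing the ester cis to C4 as lactonisation requires.

Step 16
Reactants: 21 methyl (2Z,4R,8S,12E)-4,8,12-trimethyl-6-methylidene-14-phenyl-4-[(triethylsilyl)oxy]tetradeca-2,12-dienoate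
Product: 23 (5R)-5-[(4S,8E)-4,8-dimethyl-2-methylidene-10-phenyldec-8-en-1-yl]-5-methylfuran-2(5H)-one, via hydroxy enoate 22 (not isolated)
Conditions: TsOH·H2O (20 mol %), MeOH, rt
Reagents that add atoms: none
Why: Acid-catalysed desilylation frees the tertiary alcohol, which lactonises onto the cis-disposed ester (intramolecular transesterification) to close the lactone ring as a butenolide with C4 unchanged.

Step 17
Reactants: 23 (5R)-5-[(4S,8E)-4,8-dimethyl-2-methylidene-10-phenyldec-8-en-1-yl]-5-methylfuran-2(5H)-one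
Product: 24 (5R)-5-methyl-5-{(2RS,4S,8E)-2,4,8-trimethyl-10-phenyl-2-[(triethylsilyl)peroxy]dec-8-en-1-yl}furan-2(5H)-one
Conditions: Co(thd)2 (thd = 2,2,6,6-tetramethylheptane-3,5-dionate, 10 mol %), O2 (1 atm), Et3SiH (2 equiv), ClCH2CH2Cl, rt
Reagents that add atoms: dioxygen, O=O; triethylsilane, CC[SiH](CC)CC
Why: Mukaiyama–Isayama hydroperoxysilylation (cobalt hydride hydrogen-atom transfer, O2 capture, silyl transfer) is Markovnikov-selective and fastest at the 1,1-disubstituted alkene compared with the trisubstituted and the electron-poor butenolide alkenes, and it gives about 1:1 C6 epimers because the tertiary radical is planar.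

Step 18
Reactants: 24 (5R)-5-methyl-5-{(2RS,4S,8E)-2,4,8-trimethyl-10-phenyl-2-[(triethylsilyl)peroxy]dec-8-en-1-yl}furan-2(5H)-one
Product: 26 plakortolide G [(3R,4aR,7aR)-3-[(2S,6E)-2,6-dimethyl-8-phenyloct-6-en-1-yl]-3,4a-dimethyltetrahydrofuro[3,2-c][1,2]dioxin-6(3H)-one], via hydroperoxide 25 (not isolated)
Conditions: HCl (cat.), MeOH, 0 °C; concentrate; Et2NH (0.5 equiv), CF3CH2OH, rt; chromatography
Reagents that add atoms: none
Why: Methanolysis frees the hydroperoxide, whose amine-catalysed intramolecular 6-exo oxa-Michael addition to the butenolide can only occur on the face that carries the C5 tether, giving the cis-fused dioxane ring (C3 R), and the (6R) target is separated from its C6 epimer (at most about half of the material).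

**Compound list**
1 | (S)-citronellol, (3S)-3,7-dimethyloct-6-en-1-ol | OCC[C@@H](C)CCC=C(C)C | starting material
2 | tert-butyl{[(3S)-3,7-dimethyloct-6-en-1-yl]oxy}dimethylsilane | CC(C)(C)[Si](C)(C)OCC[C@@H](C)CCC=C(C)C | intermediate
3 | tert-butyl{[(3S)-5-(5,5-dimethyl-1,2,4-trioxolan-3-yl)-3-methylpentyl]oxy}dimethylsilane (ozonide, both epimers) | CC(C)(C)[Si](C)(C)OCC[C@@H](C)CCC1OOC(C)(C)O1 | intermediate
4 | (4S)-6-[(tert-butyldimethylsilyl)oxy]-4-methylhexan-1-ol | CC(C)(C)[Si](C)(C)OCC[C@@H](C)CCCO | intermediate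
5 | tert-butyl{[(3S)-6-iodo-3-methylhexyl]oxy}dimethylsilane | CC(C)(C)[Si](C)(C)OCC[C@@H](C)CCCI | intermediate
6 | tert-butyldimethyl{[(3S)-3-methyloct-7-yn-1-yl]oxy}silane | CC(C)(C)[Si](C)(C)OCC[C@@H](C)CCCC#C | intermediate
7 | benzyl chloride | ClCc1ccccc1 | starting material
8 | {(1E,6S)-8-[(tert-butyldimethylsilyl)oxy]-2,6-dimethyloct-1-en-1-yl}dimethylalane | CC(C)(C)[Si](C)(C)OCC[C@@H](C)CCC/C(C)=C/[Al](C)C | intermediate
9 | tert-butyl{[(3S,7E)-3,7-dimethyl-9-phenylnon-7-en-1-yl]oxy}dimethylsilane | CC(C)(C)[Si](C)(C)OCC[C@@H](C)CCC/C(C)=C/Cc1ccccc1 | intermediate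
10 | (3S,7E)-3,7-dimethyl-9-phenylnon-7-en-1-ol | OCC[C@@H](C)CCC/C(C)=C/Cc1ccccc1 | intermediate
11 | (3S,7E)-3,7-dimethyl-9-phenylnon-7-enal | O=CC[C@@H](C)CCC/C(C)=C/Cc1ccccc1 | intermediate
12 | (4S,8E)-4,8-dimethyl-10-phenyldec-8-en-2-ol (C2 epimers) | CC(O)C[C@@H](C)CCC/C(C)=C/Cc1ccccc1 | intermediate
13 | (4S,8E)-4,8-dimethyl-10-phenyldec-8-en-2-one | CC(=O)C[C@@H](C)CCC/C(C)=C/Cc1ccccc1 | intermediate
14 | trimethyl{[(4S,8E)-4,8-dimethyl-10-phenyldeca-1,8-dien-2-yl]oxy}silane | C=C(O[Si](C)(C)C)C[C@@H](C)CCC/C(C)=C/Cc1ccccc1 | intermediate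
15 | methyl pyruvate | COC(=O)C(C)=O | starting material
16 | methyl (2R,6S,10E)-2,6,10-trimethyl-4-oxo-12-phenyl-2-[(trimethylsilyl)oxy]dodec-10-enoate | COC(=O)[C@](C)(O[Si](C)(C)C)CC(=O)C[C@@H](C)CCC/C(C)=C/Cc1ccccc1 | intermediate
17 | methyl (2R,6S,10E)-2-hydroxy-2,6,10-trimethyl-4-oxo-12-phenyldodec-10-enoate | COC(=O)[C@](C)(O)CC(=O)C[C@@H](C)CCC/C(C)=C/Cc1ccccc1 | intermediate
18 | methyl (2R,6S,10E)-2,6,10-trimethyl-4-oxo-12-phenyl-2-[(triethylsilyl)oxy]dodec-10-enoate | COC(=O)[C@](C)(O[Si](CC)(CC)CC)CC(=O)C[C@@H](C)CCC/C(C)=C/Cc1ccccc1 | intermediate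
19 | methyl (2R,6S,10E)-2,6,10-trimethyl-4-methylidene-12-phenyl-2-[(triethylsilyl)oxy]dodec-10-enoate | COC(=O)[C@](C)(O[Si](CC)(CC)CC)CC(=C)C[C@@H](C)CCC/C(C)=C/Cc1ccccc1 | intermediate
20 | (2R,6S,10E)-2,6,10-trimethyl-4-methylidene-12-phenyl-2-[(triethylsilyl)oxy]dodec-10-enal | O=C[C@](C)(O[Si](CC)(CC)CC)CC(=C)C[C@@H](C)CCC/C(C)=C/Cc1ccccc1 | intermediate
21 | methyl (2Z,4R,8S,12E)-4,8,12-trimethyl-6-methylidene-14-phenyl-4-[(triethylsilyl)oxy]tetradeca-2,12-dienoate | COC(=O)/C=C\[C@](C)(O[Si](CC)(CC)CC)CC(=C)C[C@@H](C)CCC/C(C)=C/Cc1ccccc1 | intermediate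
22 | methyl (2Z,4R,8S,12E)-4-hydroxy-4,8,12-trimethyl-6-methylidene-14-phenyltetradeca-2,12-dienoate | COC(=O)/C=C\[C@](C)(O)CC(=C)C[C@@H](C)CCC/C(C)=C/Cc1ccccc1 | intermediate
23 | (5R)-5-[(4S,8E)-4,8-dimethyl-2-methylidene-10-phenyldec-8-en-1-yl]-5-methylfuran-2(5H)-one | O=C1C=C[C@@](C)(CC(=C)C[C@@H](C)CCC/C(C)=C/Cc2ccccc2)O1 | intermediate
24 | (5R)-5-methyl-5-{(2RS,4S,8E)-2,4,8-trimethyl-10-phenyl-2-[(triethylsilyl)peroxy]dec-8-en-1-yl}furan-2(5H)-one | O=C1C=C[C@@](C)(CC(C)(OO[Si](CC)(CC)CC)C[C@@H](C)CCC/C(C)=C/Cc2ccccc2)O1 | intermediate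
25 | (5R)-5-[(2RS,4S,8E)-2-hydroperoxy-2,4,8-trimethyl-10-phenyldec-8-en-1-yl]-5-methylfuran-2(5H)-one | O=C1C=C[C@@](C)(CC(C)(OO)C[C@@H](C)CCC/C(C)=C/Cc2ccccc2)O1 | intermediate
26 | plakortolide G, (3R,4aR,7aR)-3-[(2S,6E)-2,6-dimethyl-8-phenyloct-6-en-1-yl]-3,4a-dimethyltetrahydrofuro[3,2-c][1,2]dioxin-6(3H)-one | C/C(=C\Cc1ccccc1)CCC[C@H](C)C[C@]1(C)C[C@@]2(C)OC(=O)C[C@H]2OO1 | target

**Step count and risks**
Total step count: 18. Longest linear sequence: 18 steps (1 → 26); 7 and 15 are purchased coupling partners.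

The three steps most likely to fail are step 17, step 11 and step 15.

Step 17 is the weakest point. The side-chain trisubstituted alkene may compete for the cobalt hydride, and the doubly activated C14 methylene may autoxidise. The fallback masks that alkene; it sets out from butenolide 23 and comes back at target 26. mCPBA (1.0 equiv, CH2Cl2, −20 °C) epoxidises the electron-rich trisubstituted alkene in preference to the 1,1-disubstituted one and leaves the butenolide, giving (5R)-5-{(4S)-7-(3-benzyl-2-methyloxiran-2-yl)-4-methyl-2-methylideneheptyl}-5-methylfuran-2(5H)-one F8 (both trans-epoxides). Hydroperoxysilylation under the conditions of step 17 then has a single reactive alkene and gives the triethylsilyl peroxide F9. Methanolysis gives the hydroperoxide F10, and Et2NH in CF3CH2OH closes it to the epoxy peroxylactone F11. Stereospecific deoxygenation with Ph3P=Se and CF3CO2H (CH2Cl2, rt) proceeds through an episelenide with retention and returns the (E)-alkene, giving 26 after separation from the C6 epimer. The compatibility of this deoxygenation with the peroxide is the unproven part of the fallback.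

Step 11 may give low conversion or a diastereomer ratio below about 95:5 with this enolsilane, and the 1,5-related diastereomers are unlikely to separate. The fallback keeps the same bond construction but hands control to a covalent auxiliary; it sets out from enolsilane 14 and comes back at aldehyde 20. (+)-8-Phenylmenthol is esterified with pyruvic acid (DCC, DMAP, CH2Cl2) to (1S,2R,5S)-5-methyl-2-(2-phenylpropan-2-yl)cyclohexyl 2-oxopropanoate F1. SnCl4-promoted Mukaiyama aldol addition of 14 to F1 (CH2Cl2, −78 °C) occurs on the chelated s-cis keto ester from the face not covered by the phenyl ring and gives the (2R)-hydroxy keto ester F2. Et3SiOTf with 2,6-lutidine gives the triethylsilyl ether F3, and Takai–Lombardo methylenation gives the methylidene ester F4. Excess i-Bu2AlH (CH2Cl2, −78 → 0 °C) cleaves the auxiliary ester to (2R,6S,10E)-2,6,10-trimethyl-4-methylidene-12-phenyl-2-[(triethylsilyl)oxy]dodec-10-en-1-ol F5 with recovery of the auxiliary. Dess–Martin oxidation of F5 gives 20. The facial sense is derived from the usual chelate model for this auxiliary and should be confirmed on the first adduct.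

Step 15 may give poor Z:E selectivity on the hindered α-quaternary aldehyde. The fallback sets the Z geometry by alkyne semi-hydrogenation instead; it sets out from aldehyde 20 and comes back at enoate 21. Ohira–Bestmann homologation (dimethyl (1-diazo-2-oxopropyl)phosphonate, K2CO3, MeOH) gives triethyl{[(3R,7S,11E)-3,7,11-trimethyl-5-methylidene-13-phenyltridec-11-en-1-yn-3-yl]oxy}silane F6. Deprotonation with n-BuLi (THF, −78 °C) and acylation with methyl chloroformate gives methyl (4R,8S,12E)-4,8,12-trimethyl-6-methylidene-14-phenyl-4-[(triethylsilyl)oxy]tetradec-12-en-2-ynoate F7. Syn semi-hydrogenation (H2, Pd/CaCO3 poisoned with Pb(OAc)2, quinoline, EtOAc) gives 21.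

**Further compounds**
F1 | step 11 | (1S,2R,5S)-5-methyl-2-(2-phenylpropan-2-yl)cyclohexyl 2-oxopropanoate | C[C@H]1CC[C@@H]([C@H](C1)OC(=O)C(C)=O)C(C)(C)c2ccccc2
F2 | step 11 | (1S,2R,5S)-5-methyl-2-(2-phenylpropan-2-yl)cyclohexyl (2R,6S,10E)-2-hydroxy-2,6,10-trimethyl-4-oxo-12-phenyldodec-10-enoate | C[C@H]1CC[C@@H]([C@H](C1)OC(=O)[C@](C)(O)CC(=O)C[C@@H](C)CCC/C(C)=C/Cc2ccccc2)C(C)(C)c3ccccc3
F3 | step 11 | (1S,2R,5S)-5-methyl-2-(2-phenylpropan-2-yl)cyclohexyl (2R,6S,10E)-2,6,10-trimethyl-4-oxo-12-phenyl-2-[(triethylsilyl)oxy]dodec-10-enoate | C[C@H]1CC[C@@H]([C@H](C1)OC(=O)[C@](C)(O[Si](CC)(CC)CC)CC(=O)C[C@@H](C)CCC/C(C)=C/Cc2ccccc2)C(C)(C)c3ccccc3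
F4 | step 11 | (1S,2R,5S)-5-methyl-2-(2-phenylpropan-2-yl)cyclohexyl (2R,6S,10E)-2,6,10-trimethyl-4-methylidene-12-phenyl-2-[(triethylsilyl)oxy]dodec-10-enoate | C[C@H]1CC[C@@H]([C@H](C1)OC(=O)[C@](C)(O[Si](CC)(CC)CC)CC(=C)C[C@@H](C)CCC/C(C)=C/Cc2ccccc2)C(C)(C)c3ccccc3
F5 | step 11 | (2R,6S,10E)-2,6,10-trimethyl-4-methylidene-12-phenyl-2-[(triethylsilyl)oxy]dodec-10-en-1-ol | OC[C@](C)(O[Si](CC)(CC)CC)CC(=C)C[C@@H](C)CCC/C(C)=C/Cc1ccccc1
F6 | step 15 | triethyl{[(3R,7S,11E)-3,7,11-trimethyl-5-methylidene-13-phenyltridec-11-en-1-yn-3-yl]oxy}silane | C#C[C@](C)(O[Si](CC)(CC)CC)CC(=C)C[C@@H](C)CCC/C(C)=C/Cc1ccccc1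
F7 | step 15 | methyl (4R,8S,12E)-4,8,12-trimethyl-6-methylidene-14-phenyl-4-[(triethylsilyl)oxy]tetradec-12-en-2-ynoate | COC(=O)C#C[C@](C)(O[Si](CC)(CC)CC)CC(=C)C[C@@H](C)CCC/C(C)=C/Cc1ccccc1
F8 | step 17 | (5R)-5-{(4S)-7-(3-benzyl-2-methyloxiran-2-yl)-4-methyl-2-methylideneheptyl}-5-methylfuran-2(5H)-one (both trans-epoxides) | O=C1C=C[C@@](C)(CC(=C)C[C@@H](C)CCCC2(C)OC2Cc3ccccc3)O1
F9 | step 17 | (5R)-5-{(2RS,4S)-7-(3-benzyl-2-methyloxiran-2-yl)-2,4-dimethyl-2-[(triethylsilyl)peroxy]heptyl}-5-methylfuran-2(5H)-one | O=C1C=C[C@@](C)(CC(C)(OO[Si](CC)(CC)CC)C[C@@H](C)CCCC2(C)OC2Cc3ccccc3)O1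
F10 | step 17 | (5R)-5-{(2RS,4S)-7-(3-benzyl-2-methyloxiran-2-yl)-2-hydroperoxy-2,4-dimethylheptyl}-5-methylfuran-2(5H)-one | O=C1C=C[C@@](C)(CC(C)(OO)C[C@@H](C)CCCC2(C)OC2Cc3ccccc3)O1
F11 | step 17 | (3RS,4aR,7aR)-3-{(2S)-5-(3-benzyl-2-methyloxiran-2-yl)-2-methylpentyl}-3,4a-dimethyltetrahydrofuro[3,2-c][1,2]dioxin-6(3H)-one | CC1(CCC[C@H](C)CC2(C)C[C@@]3(C)OC(=O)C[C@H]3OO2)OC1Cc4ccccc4
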